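**Retrosynthetic overview**
- Target ⇐ lipase acetylation at O18 of nargenicin ⇐ Yamaguchi closure of the C1–O17 lactone; the C9 pyrrole ester and C11–OH come together from an Evans–Tishchenko reaction.
- Ring B and the C8–O13 ether ⇐ silicon-tethered intramolecular Diels–Alder from O13 onto the ring A enone (C7–C8, C11–C12), then capture of the C8 allyl cation by O13.
- C1–C3 arm with C4, C13 and C2 ⇐ catalyst-controlled desymmetrising Michael addition of an O13-bound pyruvate onto one enone arm of a p-quinol.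
- p-Quinol ⇐ vinyllithium of the C14–C19 fragment (from methyl (R)-lactate) plus quinone monoketal ⇐ oxidative dearomatisation of 4-methoxyphenol.
- Ring order: ring A (from the arene) → temporary six-membered lactone → ring B → tetrahydrofuran bridge → ten-membered lactone.

Assumption: "18-O-aacetyl" is read as 18-O-acetyl and the given SMILES is the target; C1–C19 below follow nargenicin numbering (C1 lactone carbonyl, C13 ether-bearing quaternary carbon, ring A = C4,5,6,7,12,13, ring B = C7–C12).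

The route is a paper proposal: nothing has been run, and a step that goes beyond precedent is marked in its Why line.

**Route**

Step 1
Reactants: 1 methyl (R)-lactate
Product: 2 methyl (2R)-2-[(tert-butyldimethylsilyl)oxy]propanoate
Conditions: TBSCl, imidazole, DMF, 23 °C
Reagents that add atoms: tert-butyldimethylsilyl chloride, C[Si](C)(Cl)C(C)(C)C
Why: Standard silyl ether formation; the C18 stereocentre (R) comes from the lactate and is not touched.

Step 2
Reactants: 2 methyl (2R)-2-[(tert-butyldimethylsilyl)oxy]propanoate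
Product: 3 (2R)-2-[(tert-butyldimethylsilyl)oxy]propanal
Conditions: iBu2AlH, CH2Cl2, −78 °C; potassium sodium tartrate (aq) work-up
Reagents that add atoms: none
Why: Partial ester reduction stops at the aluminium hemiacetal at −78 °C, so the aldehyde is released only on work-up and C18 does not epimerise.

Step 3
Reactants: 3 (2R)-2-[(tert-butyldimethylsilyl)oxy]propanal
Product: 4 (3R,4S,5R)-5-[(tert-butyldimethylsilyl)oxy]-3-methylhex-1-en-4-ol
Conditions: (R,R)-diisopropyl tartrate (Z)-crotylboronate, 4 Å MS, PhMe, −78 °C; then H2O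
Reagents that add atoms: (R,R)-diisopropyl tartrate (Z)-crotylboronate, C/C=C\CB1O[C@@H](C(=O)OC(C)C)[C@H](C(=O)OC(C)C)O1
Why: Roush asymmetric crotylboration: the (Z)-crotyl unit gives the 16,17-syn relationship through a chair transition state, and the tartrate and the Felkin preference of the α-silyloxy aldehyde are matched for the 17,18-anti product.

Step 4
Reactants: 4 (3R,4S,5R)-5-[(tert-butyldimethylsilyl)oxy]-3-methylhex-1-en-4-ol
Product: 5 (3R,4S,5R)-5-[(tert-butyldimethylsilyl)oxy]-3-methyl-4-[(triethylsilyl)oxy]hex-1-ene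
Conditions: Et3SiOTf, 2,6-lutidine, CH2Cl2, −78 °C
Reagents that add atoms: triethylsilyl triflate, CC[Si](CC)(CC)OS(=O)(=O)C(F)(F)F
Why: Silylation of the hindered C17 alcohol with a group that can later be removed by dilute acid without loss of the C18 TBS ether.

Step 5
Reactants: 5 (3R,4S,5R)-5-[(tert-butyldimethylsilyl)oxy]-3-methyl-4-[(triethylsilyl)oxy]hex-1-ene
Product: 7 (2S,3S,4R)-4-[(tert-butyldimethylsilyl)oxy]-2-methyl-3-[(triethylsilyl)oxy]pentanal, via ozonide 6 (not isolated)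
Conditions: O3, CH2Cl2, −78 °C; then PPh3, −78 to 23 °C
Reagents that add atoms: ozone, [O-][O+]=O
Why: Ozonolysis with reductive work-up cleaves the only alkene; the α-stereocentre (C16) is kept by working cold and using the aldehyde directly.

Step 6
Reactants: 7 (2S,3S,4R)-4-[(tert-butyldimethylsilyl)oxy]-2-methyl-3-[(triethylsilyl)oxy]pentanal
Product: 8 (2Z,4R,5S,6R)-6-[(tert-butyldimethylsilyl)oxy]-2-iodo-4-methyl-5-[(triethylsilyl)oxy]hept-2-ene
Conditions: [Ph3PCH(I)CH3]I, NaN(SiMe3)2, THF, −78 °C; then 7, −78 to −20 °C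
Reagents that add atoms: (1-iodoethyl)triphenylphosphonium iodide, CC(I)[P+](c1ccccc1)(c1ccccc1)c1ccccc1.[I-]
Why: Stork–Zhao type Wittig olefination with the non-stabilised iodo ylide gives the (Z)-2-iodoalkene (iodine cis to C16), which fixes the C14=C15 geometry of the target.

Step 7
Reactants: 9 4-methoxyphenol
Product: 10 4,4-dimethoxycyclohexa-2,5-dien-1-one
Conditions: PhI(OAc)2, MeOH, 0 °C
Reagents that add atoms: methanol, CO
Why: Oxidative dearomatisation of the phenol by the trivalent iodine reagent with methanol capture at the para carbon gives the symmetric quinone monoketal that becomes ring A.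

Step 8
Reactants: 8 (2Z,4R,5S,6R)-6-[(tert-butyldimethylsilyl)oxy]-2-iodo-4-methyl-5-[(triethylsilyl)oxy]hept-2-ene; 10 4,4-dimethoxycyclohexa-2,5-dien-1-one
Product: 13 4-hydroxy-4-[(2Z,4R,5S,6R)-6-[(tert-butyldimethylsilyl)oxy]-4-methyl-5-[(triethylsilyl)oxy]hept-2-en-2-yl]cyclohexa-2,5-dien-1-one, via vinyllithium 11 (not isolated), via ketal carbinol 12 (not isolated)
Conditions: tBuLi (2.1 equiv), Et2O, −78 °C; then 10, −78 °C; then AcOH, H2O, THF, 0 to 23 °C
Reagents that add atoms: water, O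
Why: Iodine–lithium exchange with retention of alkene geometry, 1,2-addition to the dienone carbonyl and mild ketal hydrolysis give the p-quinol; C13 is not yet a stereocentre because the two enone arms are equivalent.

Step 9
Reactants: 13 the p-quinol
Product: 14 pyruvate (2-oxopropanoate) ester of the tertiary alcohol of 13
Conditions: pyruvoyl chloride (freshly distilled), pyridine, CH2Cl2, −20 °C
Reagents that add atoms: pyruvoyl chloride, CC(=O)C(Cl)=O
Why: Acylation of the tertiary quinol hydroxyl with a reactive α-keto acid chloride under weak base, which installs C1–C3 on O13 without starting the Michael addition.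

Step 10
Reactants: 14 the p-quinol pyruvate
Product: 15 cis-fused keto lactone: ring A cyclohexenone (C6 ketone, C7=C12) fused at C4–C13 to a six-membered 2,3-dioxo lactone (O13–C1(=O)–C2(=O)–C3H2–C4), new C3–C4 bond on the O13 face
Conditions: 1-[3,5-bis(trifluoromethyl)phenyl]-3-[trans-2-(dimethylamino)cyclohexyl]thiourea (10 mol%, the antipode that gives 15), PhMe, −20 °C
Reagents that add atoms: none
Why: Proposed new method: the amine of the bifunctional catalyst enolises the pyruvate while the thiourea binds the dienone carbonyl, so the C3 enol carbon adds 6-exo to only one of the two enone arms, the ester tether forcing a cis-fused lactone and setting C4 and C13 together; the closest known reactions are thiourea- and amine-catalysed desymmetrising intramolecular Michael additions of tethered 1,3-dicarbonyl and aldehyde donors to cyclohexadienones; the arm selected by each catalyst antipode is unproven and is to be established on the first run.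

Step 11
Reactants: 15 the keto lactone
Product: 16 (2S)-hydroxy lactone (C2–OH cis to the C4–C5 bond on the lactone ring)
Conditions: NaBH4 (0.3 equiv), MeOH/CH2Cl2, −78 °C
Reagents that add atoms: none
Why: Chemoselective reduction of the activated α-keto lactone carbonyl in the presence of the enone; hydride attack on the convex face of the cis-fused bicycle gives the equatorial (2S) alcohol, which is also the more stable epimer.

Step 12
Reactants: 16 the (2S)-hydroxy lactone
Product: 18 methyl (2S)-2-methoxy-3-(ring A)propanoate with free tertiary C13–OH (ring A = 4-substituted cyclohex-2-enone carrying the C14–C19 chain), via lithium carboxylate 17 (not isolated)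
Conditions: LiOH, THF/H2O, 0 °C; evaporate; then Ag2O, MeI, DMF, 23 °C
Reagents that add atoms: lithium hydroxide, [Li+].[OH-]; iodomethane, CI
Why: Saponification opens the lactone irreversibly and frees O13, then carboxylate alkylation and Purdie methylation of the α-hydroxy ester give the C1 ester and the C2 methyl ether while the hindered tertiary alcohol stays free.

Step 13
Reactants: 18 the hydroxy ester; 19 (E)-4-acetoxy-2-methylbut-2-enal
Product: 22 silaketal-bridged Diels–Alder adduct: ring B cyclohexene (C8–OAc, C9=C10–Me, C11–O) cis-fused to ring A on the O13 face, O11 and O13 joined by Si(iPr)2, via silyl triflate 20 (not isolated), via silaketal triene 21 (not isolated)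
Conditions: iPr2Si(OTf)2 (1.0 equiv), 2,6-lutidine, CH2Cl2, −78 °C; then 19, Et3N, −78 to 0 °C; pentane filtration of the ammonium salts; then PhMe, 90 °C
Reagents that add atoms: diisopropylsilyl bis(triflate), CC(C)[Si](OS(=O)(=O)C(F)(F)F)(OS(=O)(=O)C(F)(F)F)C(C)C
Why: Silicon-tethered intramolecular Diels–Alder reaction: soft enolisation of the enal gives the silyl dienol ether on O13, and the short tether forces the C11–C12 and C7–C8 bonds, the O13 face and the cis C7/C12 fusion; the amine salts are removed before heating so that the β-acetoxy ketone of the adduct does not eliminate, and the C8 and C11 configurations of the adduct do not matter because both are erased later (steps 15 and 17).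

Step 14
Reactants: 22 the silaketal adduct
Product: 24 C5=C6 enol triflate of 22, via potassium enolate 23 (not isolated)
Conditions: KN(SiMe3)2, THF, −78 °C; then PhNTf2, −78 °C
Reagents that add atoms: N-phenylbis(trifluoromethanesulfonimide), O=S(=O)(N(c1ccccc1)S(=O)(=O)C(F)(F)F)C(F)(F)F
Why: Kinetic deprotonation of the C6 ketone at the C5 methylene rather than the ring-fusion C7 methine (whose enolate would expel the C8 acetate), then O-triflation in the cold; both hydroxyls are masked by the tether at this point.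

Step 15
Reactants: 24 the enol triflate
Product: 26 tricyclic ether: C8–O13 tetrahydrofuran bridge closed, C9=C10–Me, free C11–OH, C5=C6 enol triflate, via acetoxysilyl ether 25 (not isolated)
Conditions: Me3SiOTf (10 mol%), CH2Cl2, −78 to −40 °C; then MeOH, K2CO3 (1.1 equiv), 0 to 23 °C
Reagents that add atoms: none
Why: Lewis acid ionisation of the allylic acetate gives a cation stabilised at the methyl-bearing C10 terminus, the O13 silyl ether oxygen captures C8 on the only face it can reach to close the five-membered ether (SN1 allylic etherification with a silyl ether as the oxygen nucleophile), acetate takes over the silyl group, and buffered methanolysis of the dioxygenated silicon frees C11–OH.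

Step 16
Reactants: 26 the tricyclic enol triflate
Product: 27 tricyclic diene alcohol (C5=C6 alkene, C9=C10–Me, C11–OH)
Conditions: Pd(OAc)2 (5 mol%), PPh3, HCO2H, Bu3N, DMF, 60 °C
Reagents that add atoms: none
Why: Formate reduction of the enol triflate through oxidative addition to zerovalent palladium and hydride transfer installs the C5=C6 alkene; allylic ethers are not ionised under these conditions.

Step 17
Reactants: 27 the tricyclic diene alcohol
Product: 28 ring B enone (C11 ketone, C9=C10–Me)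
Conditions: Dess–Martin periodinane, CH2Cl2, 0 to 23 °C
Reagents that add atoms: none
Why: Dess–Martin oxidation of the allylic alcohol; enolisation towards C12 is blocked because C12 is a bridgehead of the oxabicyclo[3.2.1]octane, so the β-alkoxy ketone does not eliminate.

Step 18
Reactants: 28 the ring B enone
Product: 30 β-hydroxy ketone (C9–OH axial and trans to the ether oxygen on C8, C10–Me equatorial, C11 ketone), via boryl ketone 29 (not isolated)
Conditions: CuCl (10 mol%), Xantphos, NaOtBu (15 mol%), B2pin2, MeOH, THF, 23 °C; then NaBO3·4H2O, THF/H2O, 23 °C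
Reagents that add atoms: sodium perborate, [Na+].[Na+].O[B-]1(O)OO[B-](O)(O)OO1
Why: Conjugate borylation by a monovalent copper boryl occurs axially on the face away from the O13–C13 bridge, oxidation of the C–B bond with retention gives C9–OH, and C10 equilibrates to the equatorial methyl epimer because the axial one clashes with both bridge bonds.

Step 19
Reactants: 30 the β-hydroxy ketone; 31 tert-butyl 2-formyl-1H-pyrrole-1-carboxylate
Product: 32 C9 (N-Boc-pyrrole-2-carboxylate) ester with free equatorial C11–OH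
Conditions: SmI2 (30 mol%), 31 (4 equiv), THF, −10 °C
Reagents that add atoms: none
Why: Evans–Tishchenko reaction: the samarium-bound hemiacetal of the C9 oxygen delivers its hydride to the C11 ketone on the same face through a six-membered transition state, giving the 1,3-anti C11 alcohol and leaving the acyl group on O9, so ring B needs no protecting group; the N-Boc group keeps the pyrrole aldehyde electrophilic enough to form the hemiacetal.

Step 20
Reactants: 32 the N-Boc pyrrole ester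
Product: 34 seco acid (C1 CO2H, C17–OH and C11–OH free, C18–OTBS, pyrrole N–H), via lithium carboxylate 33 (not isolated)
Conditions: LiOH, THF/H2O, 0 °C; then 1 M HCl to pH 2, 0 to 23 °C
Reagents that add atoms: lithium hydroxide, [Li+].[OH-]
Why: Saponification of the activated α-methoxy methyl ester also cleaves the pyrrole N-Boc carbamate, and the acidic work-up removes the triethylsilyl ether much faster than the secondary TBS ether; the hindered, electron-rich C9 pyrrole ester survives.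

Step 21
Reactants: 34 the seco acid
Product: 36 18-O-TBS-nargenicin (ten-membered lactone), via mixed anhydride 35 (not isolated)
Conditions: 2,4,6-Cl3C6H2COCl, Et3N, THF, 23 °C; then DMAP, PhMe, 80 °C, slow addition (1 mM)
Reagents that add atoms: none
Why: Yamaguchi macrolactonisation; the (Z)-alkene and the rigid tricycle hold O17 near C1, while lactonisation onto the hindered C11–OH would need a bridged eight-membered ring.

Step 22
Reactants: 36 18-O-TBS-nargenicin
Product: 37 nargenicin (18-hydroxy parent macrolide)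
Conditions: HF·pyridine, pyridine, THF, 0 to 23 °C
Reagents that add atoms: none
Why: Buffered fluoride desilylation of the last silyl ether; esters, lactone and alkenes are inert.

Step 23
Reactants: 37 nargenicin
Product: 38 18-O-acetyl-nargenicin
Conditions: Novozym 435 (immobilised Candida antarctica lipase B), vinyl acetate, MTBE, 35 °C
Reagents that add atoms: vinyl acetate, C=COC(C)=O
Why: Lipase-catalysed transesterification takes the side-chain (R)-methyl carbinol (Kazlauskas preference) and not the cage-bound C11–OH, so C18 is acetylated without protecting C11.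

**Compound list**

1 | methyl (R)-lactate | C[C@@H](O)C(=O)OC | starting material
2 | methyl (2R)-2-(TBS-oxy)propanoate | C[C@@H](O[Si](C)(C)C(C)(C)C)C(=O)OC | intermediate
3 | (2R)-2-(TBS-oxy)propanal | C[C@@H](O[Si](C)(C)C(C)(C)C)C=O | intermediate
4 | (3R,4S,5R)-5-(TBS-oxy)-3-methylhex-1-en-4-ol | C=C[C@@H](C)[C@H](O)[C@@H](C)O[Si](C)(C)C(C)(C)C | intermediate
5 | (3R,4S,5R)-5-(TBS-oxy)-3-methyl-4-(TES-oxy)hex-1-ene | C=C[C@@H](C)[C@H](O[Si](CC)(CC)CC)[C@@H](C)O[Si](C)(C)C(C)(C)C | intermediate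
6 | ozonide (1,2,4-trioxolane) of 5 | C1OC(OO1)[C@@H](C)[C@H](O[Si](CC)(CC)CC)[C@@H](C)O[Si](C)(C)C(C)(C)C | intermediate (not isolated)
7 | (2S,3S,4R)-4-(TBS-oxy)-2-methyl-3-(TES-oxy)pentanal | O=C[C@@H](C)[C@H](O[Si](CC)(CC)CC)[C@@H](C)O[Si](C)(C)C(C)(C)C | intermediate
8 | (2Z,4R,5S,6R)-6-(TBS-oxy)-2-iodo-4-methyl-5-(TES-oxy)hept-2-ene | I/C(C)=C\[C@@H](C)[C@H](O[Si](CC)(CC)CC)[C@@H](C)O[Si](C)(C)C(C)(C)C | intermediate
9 | 4-methoxyphenol | COc1ccc(O)cc1 | starting material
10 | 4,4-dimethoxycyclohexa-2,5-dien-1-one | COC1(OC)C=CC(=O)C=C1 | intermediate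
11 | vinyllithium from 8 | [Li]/C(C)=C\[C@@H](C)[C@H](O[Si](CC)(CC)CC)[C@@H](C)O[Si](C)(C)C(C)(C)C | intermediate (not isolated)
12 | 4,4-dimethoxy-1-alkenylcyclohexa-2,5-dien-1-ol (ketal carbinol) | COC1(OC)C=CC(O)(C=C1)/C(C)=C\[C@@H](C)[C@H](O[Si](CC)(CC)CC)[C@@H](C)O[Si](C)(C)C(C)(C)C | intermediate (not isolated)
13 | p-quinol: 4-hydroxy-4-[(2Z,4R,5S,6R)-6-(TBS-oxy)-4-methyl-5-(TES-oxy)hept-2-en-2-yl]cyclohexa-2,5-dien-1-one | O=C1C=CC(O)(C=C1)/C(C)=C\[C@@H](C)[C@H](O[Si](CC)(CC)CC)[C@@H](C)O[Si](C)(C)C(C)(C)C | intermediate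
14 | pyruvate ester of 13 | CC(=O)C(=O)OC1(C=CC(=O)C=C1)/C(C)=C\[C@@H](C)[C@H](O[Si](CC)(CC)CC)[C@@H](C)O[Si](C)(C)C(C)(C)C | intermediate
15 | cis-fused keto lactone (C3–C4 bond cis to O13) | O=C1C(=O)C[C@H]2CC(=O)C=C[C@]2(O1)/C(C)=C\[C@@H](C)[C@H](O[Si](CC)(CC)CC)[C@@H](C)O[Si](C)(C)C(C)(C)C | intermediate
16 | (2S)-hydroxy lactone | O[C@H]1C[C@H]2CC(=O)C=C[C@@]2(/C(C)=C\[C@@H](C)[C@H](O[Si](CC)(CC)CC)[C@@H](C)O[Si](C)(C)C(C)(C)C)OC1=O | intermediate
17 | lithium (2S)-2-hydroxy carboxylate with free C13–OH | [Li+].[O-]C(=O)[C@@H](O)C[C@H]1CC(=O)C=C[C@]1(O)/C(C)=C\[C@@H](C)[C@H](O[Si](CC)(CC)CC)[C@@H](C)O[Si](C)(C)C(C)(C)C | intermediate (not isolated)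
18 | methyl (2S)-2-methoxy ester with free C13–OH and ring A enone | COC(=O)[C@@H](OC)C[C@H]1CC(=O)C=C[C@]1(O)/C(C)=C\[C@@H](C)[C@H](O[Si](CC)(CC)CC)[C@@H](C)O[Si](C)(C)C(C)(C)C | intermediate
19 | (E)-4-acetoxy-2-methylbut-2-enal | CC(=O)OC/C=C(\C)C=O | starting material
20 | O13 diisopropylsilyl triflate of 18 | COC(=O)[C@@H](OC)C[C@H]1CC(=O)C=C[C@]1(O[Si](C(C)C)(C(C)C)OS(=O)(=O)C(F)(F)F)/C(C)=C\[C@@H](C)[C@H](O[Si](CC)(CC)CC)[C@@H](C)O[Si](C)(C)C(C)(C)C | intermediate (not isolated)
21 | silaketal triene (O13–Si(iPr)2–O–dienyl acetate) | COC(=O)[C@@H](OC)C[C@H]1CC(=O)C=C[C@]1(O[Si](C(C)C)(C(C)C)O/C=C(C)/C=C/OC(C)=O)/C(C)=C\[C@@H](C)[C@H](O[Si](CC)(CC)CC)[C@@H](C)O[Si](C)(C)C(C)(C)C | intermediate (not isolated)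
22 | silaketal-bridged Diels–Alder adduct (endo isomer drawn) | COC(=O)[C@@H](OC)C[C@H]1CC(=O)[C@H]2[C@@H](OC(C)=O)C=C(C)[C@@H](O[Si](C(C)C)(C(C)C)O3)[C@H]2[C@]13/C(C)=C\[C@@H](C)[C@H](O[Si](CC)(CC)CC)[C@@H](C)O[Si](C)(C)C(C)(C)C | intermediate
23 | potassium C5=C6 enolate of 22 | [K+].COC(=O)[C@@H](OC)C[C@H]1C=C([O-])[C@H]2[C@@H](OC(C)=O)C=C(C)[C@@H](O[Si](C(C)C)(C(C)C)O3)[C@H]2[C@]13/C(C)=C\[C@@H](C)[C@H](O[Si](CC)(CC)CC)[C@@H](C)O[Si](C)(C)C(C)(C)C | intermediate (not isolated)
24 | C5=C6 enol triflate of 22 | COC(=O)[C@@H](OC)C[C@H]1C=C(OS(=O)(=O)C(F)(F)F)[C@H]2[C@@H](OC(C)=O)C=C(C)[C@@H](O[Si](C(C)C)(C(C)C)O3)[C@H]2[C@]13/C(C)=C\[C@@H](C)[C@H](O[Si](CC)(CC)CC)[C@@H](C)O[Si](C)(C)C(C)(C)C | intermediate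
25 | tricyclic ether with C11–O–Si(iPr)2–OAc | COC(=O)[C@@H](OC)C[C@H]1C=C(OS(=O)(=O)C(F)(F)F)[C@H]2[C@H]3O[C@]1(/C(C)=C\[C@@H](C)[C@H](O[Si](CC)(CC)CC)[C@@H](C)O[Si](C)(C)C(C)(C)C)[C@@H]2[C@H](O[Si](C(C)C)(C(C)C)OC(C)=O)C(C)=C3 | intermediate (not isolated)
26 | tricyclic ether, C11–OH, enol triflate | COC(=O)[C@@H](OC)C[C@H]1C=C(OS(=O)(=O)C(F)(F)F)[C@H]2[C@H]3O[C@]1(/C(C)=C\[C@@H](C)[C@H](O[Si](CC)(CC)CC)[C@@H](C)O[Si](C)(C)C(C)(C)C)[C@@H]2[C@H](O)C(C)=C3 | intermediate
27 | tricyclic diene alcohol | COC(=O)[C@@H](OC)C[C@H]1C=C[C@H]2[C@H]3O[C@]1(/C(C)=C\[C@@H](C)[C@H](O[Si](CC)(CC)CC)[C@@H](C)O[Si](C)(C)C(C)(C)C)[C@@H]2[C@H](O)C(C)=C3 | intermediate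
28 | ring B enone | COC(=O)[C@@H](OC)C[C@H]1C=C[C@H]2[C@H]3O[C@]1(/C(C)=C\[C@@H](C)[C@H](O[Si](CC)(CC)CC)[C@@H](C)O[Si](C)(C)C(C)(C)C)[C@@H]2C(=O)C(C)=C3 | intermediate
29 | C9 pinacolboryl ketone | COC(=O)[C@@H](OC)C[C@H]1C=C[C@H]2[C@H]3O[C@]1(/C(C)=C\[C@@H](C)[C@H](O[Si](CC)(CC)CC)[C@@H](C)O[Si](C)(C)C(C)(C)C)[C@@H]2C(=O)[C@@H](C)[C@H]3B4OC(C)(C)C(C)(C)O4 | intermediate (not isolated)
30 | β-hydroxy ketone (C9–OH, C10–Me, C11=O) | COC(=O)[C@@H](OC)C[C@H]1C=C[C@H]2[C@H]3O[C@]1(/C(C)=C\[C@@H](C)[C@H](O[Si](CC)(CC)CC)[C@@H](C)O[Si](C)(C)C(C)(C)C)[C@@H]2C(=O)[C@@H](C)[C@H]3O | intermediate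
31 | tert-butyl 2-formyl-1H-pyrrole-1-carboxylate | O=Cc1cccn1C(=O)OC(C)(C)C | starting material
32 | C9 N-Boc-pyrrole-2-carboxylate, C11–OH | COC(=O)[C@@H](OC)C[C@H]1C=C[C@H]2[C@H]3O[C@]1(/C(C)=C\[C@@H](C)[C@H](O[Si](CC)(CC)CC)[C@@H](C)O[Si](C)(C)C(C)(C)C)[C@@H]2[C@H](O)[C@@H](C)[C@H]3OC(=O)c1cccn1C(=O)OC(C)(C)C | intermediate
33 | lithium C1 carboxylate (C17–OTES still on, N–H pyrrole) | [Li+].[O-]C(=O)[C@@H](OC)C[C@H]1C=C[C@H]2[C@H]3O[C@]1(/C(C)=C\[C@@H](C)[C@H](O[Si](CC)(CC)CC)[C@@H](C)O[Si](C)(C)C(C)(C)C)[C@@H]2[C@H](O)[C@@H](C)[C@H]3OC(=O)c1ccc[nH]1 | intermediate (not isolated)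
34 | seco acid | OC(=O)[C@@H](OC)C[C@H]1C=C[C@H]2[C@H]3O[C@]1(/C(C)=C\[C@@H](C)[C@H](O)[C@@H](C)O[Si](C)(C)C(C)(C)C)[C@@H]2[C@H](O)[C@@H](C)[C@H]3OC(=O)c1ccc[nH]1 | intermediate
35 | 2,4,6-trichlorobenzoic mixed anhydride of 34 | O=C(OC(=O)c1c(Cl)cc(Cl)cc1Cl)[C@@H](OC)C[C@H]1C=C[C@H]2[C@H]3O[C@]1(/C(C)=C\[C@@H](C)[C@H](O)[C@@H](C)O[Si](C)(C)C(C)(C)C)[C@@H]2[C@H](O)[C@@H](C)[C@H]3OC(=O)c1ccc[nH]1 | intermediate (not isolated)
36 | 18-O-TBS-nargenicin | CO[C@H]1C[C@H]2C=C[C@H]3[C@H]4O[C@]2(/C(C)=C\[C@@H](C)[C@@H]([C@@H](C)O[Si](C)(C)C(C)(C)C)OC1=O)[C@@H]3[C@H](O)[C@@H](C)[C@H]4OC(=O)c1ccc[nH]1 | intermediate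
37 | nargenicin (18-hydroxy parent macrolide) | CO[C@H]1C[C@H]2C=C[C@H]3[C@H]4O[C@]2(/C(C)=C\[C@@H](C)[C@@H]([C@@H](C)O)OC1=O)[C@@H]3[C@H](O)[C@@H](C)[C@H]4OC(=O)c1ccc[nH]1 | intermediate
38 | 18-O-acetyl-nargenicin | CO[C@H]1C[C@H]2C=C[C@H]3[C@H]4O[C@]2(/C(C)=C\[C@@H](C)[C@@H]([C@@H](C)OC(C)=O)OC1=O)[C@@H]3[C@H](O)[C@@H](C)[C@H]4OC(=O)c1ccc[nH]1 | target

**Step count**

Total: 23 steps. Longest linear sequence: 22 steps (steps 1–6, then 8–23; step 7 is the one-step branch).

**Steps most likely to fail, with fallbacks**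

Step 10 (catalytic desymmetrising Michael addition; new substrate class, arm selectivity unproven). Fallback: put the C2 stereocentre into the tether and let it choose the arm. The route sets out from p-quinol 13, which is esterified (DCC, DMAP, CH2Cl2) with (R)-3-iodo-2-methoxypropanoic acid to give the iodo ester F1. Its primary radical ((Me3Si)3SiH, Et3B, air, slow addition, PhH, 23 °C) closes 6-exo onto the enone arm that lets the methoxy group sit equatorial in a chair transition state, giving the methoxy lactone F2. LiOH and then MeI in DMF open F2 to hydroxy ester 18, where the main route is rejoined.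

Step 13 (tethered Diels–Alder; the tether forces a regiochemistry opposite to the electronic preference of the silyloxy diene). Fallback: build ring B by dearomatising a furan instead. The route sets out from hydroxy ester 18. Cycloaddition with 3-methylfuran (neat, 15 kbar, 23 °C) on the O13 face gives the exo oxanorbornene F3, whose nucleophilic C2 position (next to the methyl) bonds to C12. Me3SiOTf (cat.) ionises the allylic C8–O bridge bond and O13 recloses on C8, giving the tricyclic ether ketone F4 with C11–OH. Me3SiCl/Et3N followed by KN(SiMe3)2/PhNTf2 gives the silyl-protected enol triflate F5, and K2CO3/MeOH returns the main route at 26.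

Step 21 (ten-membered lactonisation next to a free C11–OH and a bulky C9 ester). Fallback: close the lactone three steps earlier, on a substrate that has neither. The route sets out from enone 28. LiOH and then dilute HCl give the enone seco acid F6, and lactonisation with 2-methyl-6-nitrobenzoic anhydride and DMAP (PhMe, 1 mM) gives the macrolactone enone F7. The conditions of step 18 then give the β-hydroxy ketone F8, and the conditions of step 19 with 31 give the N-Boc pyrrole ester F9. TFA in CH2Cl2 at 0 °C removes the Boc group and returns the main route at 36.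

**Further compounds**

F1 | step 10 | (R)-3-iodo-2-methoxypropanoate ester of p-quinol 13 | CO[C@@H](CI)C(=O)OC1(C=CC(=O)C=C1)/C(C)=C\[C@@H](C)[C@H](O[Si](CC)(CC)CC)[C@@H](C)O[Si](C)(C)C(C)(C)C
F2 | step 10 | cis-fused (2S)-methoxy lactone | CO[C@H]1C[C@H]2CC(=O)C=C[C@@]2(/C(C)=C\[C@@H](C)[C@H](O[Si](CC)(CC)CC)[C@@H](C)O[Si](C)(C)C(C)(C)C)OC1=O
F3 | step 13 | exo oxanorbornene adduct of 18 and 3-methylfuran (oxygen bridge C8–O–C11 on the O13 face) | COC(=O)[C@@H](OC)C[C@H]1CC(=O)[C@H]2[C@H]3O[C@H](C(C)=C3)[C@H]2[C@]1(O)/C(C)=C\[C@@H](C)[C@H](O[Si](CC)(CC)CC)[C@@H](C)O[Si](C)(C)C(C)(C)C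
F4 | step 13 | tricyclic ether ketone (C6 ketone, C8–O13 bridge, C11–OH, C9=C10–Me) | COC(=O)[C@@H](OC)C[C@H]1CC(=O)[C@H]2[C@H]3O[C@]1(/C(C)=C\[C@@H](C)[C@H](O[Si](CC)(CC)CC)[C@@H](C)O[Si](C)(C)C(C)(C)C)[C@@H]2[C@H](O)C(C)=C3
F5 | step 13 | C11 trimethylsilyl ether of enol triflate 26 | COC(=O)[C@@H](OC)C[C@H]1C=C(OS(=O)(=O)C(F)(F)F)[C@H]2[C@H]3O[C@]1(/C(C)=C\[C@@H](C)[C@H](O[Si](CC)(CC)CC)[C@@H](C)O[Si](C)(C)C(C)(C)C)[C@@H]2[C@H](O[Si](C)(C)C)C(C)=C3
F6 | step 21 | enone seco acid (C1 CO2H, C17–OH, C18–OTBS, C11 ketone) | OC(=O)[C@@H](OC)C[C@H]1C=C[C@H]2[C@H]3O[C@]1(/C(C)=C\[C@@H](C)[C@H](O)[C@@H](C)O[Si](C)(C)C(C)(C)C)[C@@H]2C(=O)C(C)=C3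
F7 | step 21 | macrolactone enone | CO[C@H]1C[C@H]2C=C[C@H]3[C@H]4O[C@]2(/C(C)=C\[C@@H](C)[C@@H]([C@@H](C)O[Si](C)(C)C(C)(C)C)OC1=O)[C@@H]3C(=O)C(C)=C4
F8 | step 21 | macrolactone β-hydroxy ketone | CO[C@H]1C[C@H]2C=C[C@H]3[C@H]4O[C@]2(/C(C)=C\[C@@H](C)[C@@H]([C@@H](C)O[Si](C)(C)C(C)(C)C)OC1=O)[C@@H]3C(=O)[C@@H](C)[C@H]4O
F9 | step 21 | N-Boc derivative of 36 | CO[C@H]1C[C@H]2C=C[C@H]3[C@H]4O[C@]2(/C(C)=C\[C@@H](C)[C@@H]([C@@H](C)O[Si](C)(C)C(C)(C)C)OC1=O)[C@@H]3[C@H](O)[C@@H](C)[C@H]4OC(=O)c1cccn1C(=O)OC(C)(C)C
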